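A bis adduct that halves in 0.056 d under attack by the coupling partner at its charged strength, against 0.21 d by its own decay, looks bound for triple product. I began from that comparison on this flask, where the substrate arrives in portions and takes up the partner step by step.

substrate 0.10 M (in portions, 2); coupling partner 0.0950 M; time 10 d; the portions of substrate follow each other after 6.0 h, the first at the start

    coupling partner + mono adduct → bis adduct (k1 = 2.83 × 10⁻⁴ /M/s)
    bis adduct → decomposed reagent (k2 = 3.84 × 10⁻⁵ /s)
    crystals ⇌ triple product, rate k3*(cs3 - [triple product]) while solid is left; crystals form when [triple product] > cs3 (cs3 = 5.0 mM, k3 = 3.03 × 10⁻⁴ /s)
    substrate + coupling partner → mono adduct (k4 = 8.96 × 10⁻⁴ /M/s)
    coupling partner + bis adduct → triple product (k5 = 0.00152 /M/s)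

- why nothing more happens at 10 d, or that something still does (all of the substrate has reacted / forward and back rates have come level / the coupling partner has run out first / it is still moving)
- the triple product standing at 10 d, as a percentage of the substrate charged
- the mono adduct standing at 10 d, as a percentage of the substrate charged
- amount of triple product if the flask were left three thousand times as long, in percent of the substrate charged

- what is said of triple product includes crystals
- crystals is a solid; its amount is given per volume of the solution
- the reaction counts as stopped when no species that holds the substrate changes by six tenths of a point or more over the second half of the time
- run time (flask): 10 d

The bench rule says that the shorter half-life takes the material. At the charged strength, I divided the rate of step 5 by the rate of step 2, so that the bis adduct and time both dropped out. That gave a lead of 3.76 for the partner path, so 79.0% of the bis adduct would go on to triple product.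

But the rate of step 5 is proportional to the partner, so its half-life stretches as the partner is used. The two paths run level when the partner stands at a fraction of its charge equal to the step 2 constant over the step 5 constant times that charge. This crossing fraction is 0.266, and below it decay takes the larger share.

The charges allow at most 31.7% triple product. The half-life of mono adduct by step 1 at charged strength, 0.30 d, is short against 10 d, so I expected the partner to fall past the crossing fraction within the run. My hand reckoning stopped there: the share of bis adduct reaching triple product should end below the starting figure.

The forecast said the coupling partner has run out first. It put triple product at 7.5% (6% to 9.5%), mono adduct at 50% (45% to 54%), and the long-term triple product at 7.5% (6% to 9.5%), reasoning that once “the partner is gone no more triple product can form”.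

The simulation gave the coupling partner has run out first, with 0% of the partner left, triple product at 7.29%, mono adduct at 52.0%, and 7.29% in the long term. This flask held 7.29% triple product against 10.6% decomposed reagent, a share of 40.9%. A neighbour flask, charged with 0.16 M of partner, has a crossing fraction of 0.158, lower than this flask's. At 10.0 d, that neighbour flask held 24.0% triple product against 20.1% decomposed reagent, a share of 54.5%.

(All constants were chosen freely; no experiment stands behind them.)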